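**Retrosynthetic overview**
1. The last step is hydrogenolysis of four O-benzyl groups on rings B and D. Ring A is never protected.
2. The key disconnection breaks C4–C4a, O1–C2 and C2–H in one flask. The fragments are phloroglucinol and a 1-aroylvinyl 4-(benzyloxy)benzoate, so the ester of the target already sits on the future C3.
3. In that flask ring C closes by Friedel–Crafts conjugate addition followed by ketalisation–dehydration. The ester carbonyl then bridges to C2 as a temporary cis-fused 1,3-dioxolan-2-ylium ring. Hydride opens this ring and sets C2/C3 cis under a chiral counter-anion (dynamic kinetic resolution).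
4. The enone ester comes from methyl tri-O-benzylgallate by one-carbon homologation, carboxylate displacement and α-methylenation.
5. Ring order: A, B and D are bought as arenes. Ring C and the temporary dioxolanylium ring form together in step 4.

Assumption: the (R)-configured acid catalyst of step 4 is taken to give the (2R,3R) series (its mirror image is used if the sense proves opposite), and 1 and 3 are bought as catalogue compounds.

**Step 1**
Reactants: 1 methyl 3,4,5-tris(benzyloxy)benzoate
Product: 2 2-chloro-1-[3,4,5-tris(benzyloxy)phenyl]ethan-1-one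
Conditions: ICH2Cl (1.5 equiv), MeLi·LiBr (1.4 equiv, slow addition), THF/Et2O, −78 °C; AcOH quench at −78 °C
Reagents that add atoms: chloroiodomethane, ClCI
Why: Carbenoid homologation of an ester (chloromethyllithium acylation): iodine–lithium exchange is faster than attack of MeLi on the ester, the carbenoid adds once at −78 °C, the acid quench before warming prevents a second addition, the benzyl ethers are inert and no stereocentre is formed.

**Step 2**
Reactants: 2 2-chloro-1-[3,4,5-tris(benzyloxy)phenyl]ethan-1-one; 3 4-(benzyloxy)benzoic acid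
Product: 4 2-oxo-2-[3,4,5-tris(benzyloxy)phenyl]ethyl 4-(benzyloxy)benzoate
Conditions: K2CO3 (1.1 equiv), DMF, rt
Reagents that add atoms: none
Why: SN2 esterification of a carboxylate with an α-chloro ketone (phenacyl-ester formation): the carbonyl-activated primary chloride is displaced cleanly at room temperature and nothing else in either partner reacts with carbonate.

**Step 3**
Reactants: 4 2-oxo-2-[3,4,5-tris(benzyloxy)phenyl]ethyl 4-(benzyloxy)benzoate
Product: 5 3-oxo-3-[3,4,5-tris(benzyloxy)phenyl]prop-1-en-2-yl 4-(benzyloxy)benzoate (CH2=C(OCOAr)–CO–Ar, a captodative enone)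
Conditions: (CH2O)n (3 equiv), iPr2NH·CF3CO2H (1 equiv), CF3CO2H (10 mol %), BHT (trace), THF, reflux
Reagents that add atoms: formaldehyde (from paraformaldehyde), C=O
Why: Direct α-methylenation (Mannich condensation followed by β-elimination of the amine): the only enolisable position is the CH2 between ketone and acyloxy group, the hindered ammonium salt does not touch the ester, 1-acylvinyl arenecarboxylates are an isolable class, and no stereocentre is formed.

**Step 4**
Reactants: 5 3-oxo-3-[3,4,5-tris(benzyloxy)phenyl]prop-1-en-2-yl 4-(benzyloxy)benzoate; 6 phloroglucinol (anhydrous, 3 equiv)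
Product: 10 (2R,3R)-5,7-dihydroxy-2-[3,4,5-tris(benzyloxy)phenyl]chroman-3-yl 4-(benzyloxy)benzoate (2,3-cis), via keto-triphenol 7 (not isolated), via 4H-chromene 8 (not isolated), via bridged acyloxonium ion 9 (not isolated)
Conditions: (R)-3,3'-bis(2,4,6-triisopropylphenyl)-1,1'-binaphthyl-2,2'-diyl N-triflylphosphoramide (10 mol %), 4 Å MS, 1,4-dioxane, rt until 5 is consumed; then Hantzsch ester (diethyl 2,6-dimethyl-1,4-dihydropyridine-3,5-dicarboxylate, 1.5 equiv), 40 °C, same flask; excess 6 washed out with water
Reagents that add atoms: none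
Why: Proposed new method: the chiral Brønsted acid activates 5 for a Friedel–Crafts conjugate addition of the very nucleophilic, threefold-symmetric 6 (only one regioisomer possible, C4–C4a bond) to give racemic 7, which closes ring C by ketalisation–dehydration to the achiral 8; reversible protonation of 8 at C3, with participation of the electron-rich 4-alkoxybenzoate carbonyl at C2, gives the cis-fused dioxolanylium ion 9, so both C3 epimers interconvert through 8 (dynamic kinetic resolution) while the Hantzsch ester transfers hydride to C2 of the faster-reacting ion pair with the chiral anion, always anti to the C3–O bond, which opens the temporary ring, returns the ester to O3 and fixes C2 and C3 as R,R and cis; the closest known reaction types are the chiral phosphoric acid/Hantzsch ester cascade transfer hydrogenation of 2,3-disubstituted quinolines (enamine–iminium dynamic kinetic resolution to cis products), the reduction of benzopyrylium ions paired with chiral phosphates, Friedel–Crafts additions of electron-rich arenes to 1-acylvinyl arenecarboxylates, and cis-selective acid/hydride reductive cyclisations of ketones that carry a 2-hydroxyaryl group.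

**Step 5**
Reactants: 10 (2R,3R)-5,7-dihydroxy-2-[3,4,5-tris(benzyloxy)phenyl]chroman-3-yl 4-(benzyloxy)benzoate
Product: 11 (2R,3R)-5,7-dihydroxy-2-(3,4,5-trihydroxyphenyl)chroman-3-yl 4-hydroxybenzoate, epigallocatechin 3-O-(4-hydroxybenzoate)
Conditions: H2 (1 atm), Pd(OH)2/C (20 wt %), THF/MeOH 1:1, rt; filtration and evaporation under argon
Reagents that add atoms: none
Why: Heterogeneous hydrogenolysis of the four O-benzyl ethers, the standard end-game of catechin ester syntheses: the alkyl ester, the C2–O1 bond and both stereocentres are untouched under neutral conditions at room temperature.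

**Compound list**
1 | methyl 3,4,5-tris(benzyloxy)benzoate | COC(=O)c1cc(OCc2ccccc2)c(OCc2ccccc2)c(OCc2ccccc2)c1 | starting material
2 | 2-chloro-1-[3,4,5-tris(benzyloxy)phenyl]ethan-1-one | O=C(CCl)c1cc(OCc2ccccc2)c(OCc2ccccc2)c(OCc2ccccc2)c1 | intermediate
3 | 4-(benzyloxy)benzoic acid | OC(=O)c1ccc(OCc2ccccc2)cc1 | starting material
4 | 2-oxo-2-[3,4,5-tris(benzyloxy)phenyl]ethyl 4-(benzyloxy)benzoate | O=C(COC(=O)c1ccc(OCc2ccccc2)cc1)c1cc(OCc2ccccc2)c(OCc2ccccc2)c(OCc2ccccc2)c1 | intermediate
5 | 3-oxo-3-[3,4,5-tris(benzyloxy)phenyl]prop-1-en-2-yl 4-(benzyloxy)benzoate | C=C(OC(=O)c1ccc(OCc2ccccc2)cc1)C(=O)c1cc(OCc2ccccc2)c(OCc2ccccc2)c(OCc2ccccc2)c1 | intermediate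
6 | phloroglucinol (benzene-1,3,5-triol) | Oc1cc(O)cc(O)c1 | starting material
7 | racemic 1-oxo-1-[3,4,5-tris(benzyloxy)phenyl]-3-(2,4,6-trihydroxyphenyl)propan-2-yl 4-(benzyloxy)benzoate (keto-triphenol, not isolated) | O=C(C(Cc1c(O)cc(O)cc1O)OC(=O)c1ccc(OCc2ccccc2)cc1)c1cc(OCc2ccccc2)c(OCc2ccccc2)c(OCc2ccccc2)c1 | intermediate
8 | 5,7-dihydroxy-2-[3,4,5-tris(benzyloxy)phenyl]-4H-chromen-3-yl 4-(benzyloxy)benzoate (achiral, not isolated) | O=C(OC1=C(c2cc(OCc3ccccc3)c(OCc3ccccc3)c(OCc3ccccc3)c2)Oc2cc(O)cc(O)c2C1)c1ccc(OCc2ccccc2)cc1 | intermediate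
9 | bridged acyloxonium ion: ring C in which C2 carries the former carbonyl O of the C3 ester, so that O3–C(aryl)–O–C2 is a cis-fused 2-[4-(benzyloxy)phenyl]-1,3-dioxolan-2-ylium ring on the face of O3; C3 is R, ring B lies on the opposite face, and the counter-ion is the chiral phosphoramidate (not isolated) | C1(c4ccc(OCc5ccccc5)cc4)=[O+][C@@]2(c4cc(OCc5ccccc5)c(OCc5ccccc5)c(OCc5ccccc5)c4)Oc3cc(O)cc(O)c3C[C@H]2O1 | intermediate
10 | (2R,3R)-5,7-dihydroxy-2-[3,4,5-tris(benzyloxy)phenyl]chroman-3-yl 4-(benzyloxy)benzoate (2,3-cis) | O=C(O[C@@H]1Cc2c(O)cc(O)cc2O[C@@H]1c1cc(OCc2ccccc2)c(OCc2ccccc2)c(OCc2ccccc2)c1)c1ccc(OCc2ccccc2)cc1 | intermediate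
11 | (2R,3R)-5,7-dihydroxy-2-(3,4,5-trihydroxyphenyl)chroman-3-yl 4-hydroxybenzoate (2,3-cis) | O=C(O[C@@H]1Cc2c(O)cc(O)cc2O[C@@H]1c1cc(O)c(O)c(O)c1)c1ccc(O)cc1 | target

**Totals**
Total step count: 5.
Longest linear sequence: 5 (1 → 2 → 4 → 5 → 10 → 11).

**Steps most likely to fail**

Step 4 carries the most risk.
- The acid may be too weak to protonate the acyloxy-substituted enol ether 8.
- Hydride may attack the acyl carbon of 9 instead of C2.
- 8 may disproportionate under acid before the Hantzsch ester is added.
- Ring A of the product may be alkylated a second time.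
- The selectivity of the ion pair is unknown.

The fallback leaves the ionic organocatalytic reduction for a metal-catalysed syn-hydrogenation. It sets out from 5 and 6, which are annulated with TsOH·H2O (5 mol %) in dioxane at 40 °C, and 8 is isolated. 8 is a tetrasubstituted enol ester whose ester carbonyl can chelate rhodium. With [Rh(cod)(DuanPhos)]BF4 (2 mol %, the ligand antipode that gives the (2R,3R) series) and H2 (50 bar) in CH2Cl2/MeOH, both hydrogens add to one face. This makes C2/C3 cis by necessity and leaves only the choice of face to the ligand. The benzyl ethers survive the homogeneous catalyst, and the way comes back at 10. No compound outside the list is made on this way (F0).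

Step 3 comes second. The α-acyloxy ketone may enolise too slowly, and 5 may polymerise or add the amine. The fallback reverses the polarity of the C3–C4 bond formation and sets out from 4. Here 4 stays the nucleophile and ring A enters as commercial 2,4,6-trihydroxybenzaldehyde. In HCl-saturated EtOAc at 0 °C (acid aldol condensation–cyclodehydration, the classical flavylium synthesis) this gives 5,7-dihydroxy-3-[4-(benzyloxy)benzoyloxy]-2-[3,4,5-tris(benzyloxy)phenyl]chromenylium chloride F2. One equivalent of Hantzsch ester transfers hydride to C4 of F2, and the way comes back at 8. 8 is then reduced under the second-stage conditions of step 4.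

Step 1 comes third. Possible problems are double addition of the carbenoid, direct attack of MeLi on the ester, and carbenoid decomposition on scale. The fallback replaces the carbenoid by a sulfur ylide and sets out from 1. Dimethylsulfoxonium methylide (trimethylsulfoxonium iodide, KOtBu, THF, reflux) acylates to dimethylsulfoxonium 2-oxo-2-[3,4,5-tris(benzyloxy)phenyl]ethylide F1, a bench-stable solid. Heating F1 with acid 3 in MeCN protonates the ylide carbon, and the carboxylate displaces dimethyl sulfoxide. The way comes back at 4 and bypasses 2.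

**Further compounds**
F1 | step 1 | dimethylsulfoxonium 2-oxo-2-[3,4,5-tris(benzyloxy)phenyl]ethylide | C[S+](C)(=O)[CH-]C(=O)c1cc(OCc2ccccc2)c(OCc2ccccc2)c(OCc2ccccc2)c1
F2 | step 3 | 5,7-dihydroxy-3-[4-(benzyloxy)benzoyloxy]-2-[3,4,5-tris(benzyloxy)phenyl]chromenylium chloride | [Cl-].O=C(Oc1cc2c(O)cc(O)cc2[o+]c1-c1cc(OCc2ccccc2)c(OCc2ccccc2)c(OCc2ccccc2)c1)c1ccc(OCc2ccccc2)cc1
F0 | step 4 | none | none
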